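**Retrosynthetic overview**
1. Haterumaimide G (14) ⇐ ester methanolysis of 13 ⇐ photochemical deconjugation of 7-en-6-one 12 (C7=C8 → C8=C17) ⇐ allylic C6 oxidation of Δ7-olefin 10.
2. 10 ⇐ acylative E1 opening of the C8–O–C12 tetrahydrofuran in 8; the lactone oxygen of sclareolide ends up as the C12 hydroxyl.
3. 8 ⇐ imide closure of 7 ⇐ photochemical radical C13–C14 bond formation/H-atom transfer on enol ether 5, which sets C13 and C12 from the α-face of the decalin-fused ring.
4. 5 ⇐ Claisen addition/dehydration on 2α-chlorosclareolide 3 ⇐ photochemical C2–H chlorination of (+)-sclareolide 1.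
5. Ring order: A/B decalin bought → temporary tetrahydrofuran (from the lactone) → succinimide → tetrahydrofuran opened.

Assumption: labdane numbering is used (C2 = CHCl, C6 = ketone, C8=C17 exocyclic, C12 = carbinol, C13 = imide CH); the SMILES is read as (2S,5S,9S,10R,12S,13R), and N-chloroamide 2 is treated as a purchasable reagent.

---

**Step 1**
Reactants: 1 (+)-sclareolide; 2 N-tert-butyl-N-chloro-3,5-bis(trifluoromethyl)benzamide
Product: 3, 2α-chlorosclareolide (equatorial Cl, 2S)
Conditions: 2 (1.2 equiv), Cs2CO3, PhH, white LEDs, 55 °C
Reagents that add atoms: 2 (Cl), CC(C)(C)N(Cl)C(=O)c1cc(cc(c1)C(F)(F)F)C(F)(F)F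
Why: Light-initiated amidyl-radical chain C–H chlorination abstracts the most accessible, electron-rich C2–H (remote from the lactone), and Cl is delivered equatorially (α) because the β-axial approach is blocked by the syn-axial C10 and C4 methyls, so C2 is set by the sclareolide framework.

**Step 2**
Reactants: 3; 4 methyl acetate
Product: 5, methyl (E)-2-(tetrahydrofuran-2-ylidene)acetate fused at C8/C9: the lactone C=O of 3 is replaced by C12=C13H–CO2Me, with the ester cis to C11H2 and trans to the ring O
Conditions: LDA, MeOAc (2.5 equiv each), THF, −78 °C, then 3, −78 → −30 °C; crude hemiketal, CSA (10 mol%), 4 Å MS, CH2Cl2, rt (two operations, one purification)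
Reagents that add atoms: methyl acetate, COC(C)=O
Why: Claisen-type addition of the ester enolate to the γ-lactone gives the β-keto-ester hemiketal, and acid dehydration/equilibration gives the conjugated exocyclic enol ether as the E isomer, which avoids the ring-O/C=O dipole repulsion of the Z form (no new stereocentre; the C2–Cl is inert at −78 °C).

**Step 3**
Reactants: 5; 6 2-bromoacetamide
Product: 7, tetrahydrofuran with C12–H α (12S) and C13 (R) bearing CO2Me and CH2CONH2
Conditions: 6 (3 equiv), fac-Ir(ppy)3 (1 mol%), Hantzsch ester (2 equiv), i-Pr3SiSH (20 mol%), 2,6-lutidine, MeCN, 450 nm LEDs, rt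
Reagents that add atoms: 2-bromoacetamide (CH2CONH2), NC(=O)CBr
Why: Proposed new method: photoreduction of 6 gives the electrophilic carbamoylmethyl radical, which should add to the nucleophilic α-carbon (C13) of the push–pull enol ether from the α-face (the β-face is shielded by the axial C8 methyl), and the resulting tertiary α-oxy C12 radical is quenched by polarity-matched H-atom transfer from the thiol/Hantzsch ester, again on the α-face (cis to H9), so that α,α-addition across the E-alkene gives (12S,13R); the closest known reactions are photoredox reductive (Giese-type) hydroalkylations of simple enol ethers, glycals and enamides with α-halocarbonyls under thiol polarity-reversal catalysis, not yet shown at the α-carbon of a β-alkoxyacrylate.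

**Step 4**
Reactants: 7
Product: 8, (12S,13R)-tetrahydrofuranyl succinimide
Conditions: NaOMe (1.1 equiv), MeOH, 0 °C → rt; AcOH quench
Reagents that add atoms: none
Why: 5-exo-trig acyl substitution of the amide nitrogen on the methyl ester (aspartimide-type closure) is faster than C13 enolisation and is driven by formation of the imide anion, which also shuts down further C13–H exchange, so both new stereocentres are kept.

**Step 5**
Reactants: 8; 9 methoxyacetic anhydride
Product: 10, Δ7-olefin with C12–O-methoxyacetate (ring-opened; 2S,5S,9S,10S,12S,13R)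
Conditions: 9 (3 equiv), FeCl3 (10 mol%), CH2Cl2, 0 °C; aq. NaHCO3
Reagents that add atoms: methoxyacetic anhydride, COCC(=O)OC(=O)COC
Why: Lewis-acid/anhydride acylative ether cleavage (as in 1,8-cineole → α-terpinyl acetate) ionises the acyl-oxonium at tertiary C8, and E1 loss of the axial C7–H gives the Zaitsev Δ7 olefin; the C12–O bond is never broken, so C12 keeps its configuration.

**Step 6**
Reactants: 10; 11 tert-butyl hydroperoxide
Product: 12, 7-en-6-one
Conditions: RVC(+)/RVC(−), undivided cell, 10 mA/mmol, Cl4NHPI (20 mol%), pyridine (2 equiv), t-BuOOH (1.5 equiv), LiClO4, acetone, rt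
Reagents that add atoms: tert-butyl hydroperoxide (O), CC(C)(C)OO
Why: N-hydroxyphthalimide-mediated electrochemical allylic C–H oxidation abstracts the only secondary allylic hydrogen (C6–H) and gives the enone via the allylic peroxide, as in Δ7 → 7-en-6-one oxidations of sterols; the trans ring fusion at C5 is the stable one and is kept.

**Step 7**
Reactants: 12
Product: 13, 8(17)-en-6-one (O-methoxyacetyl haterumaimide G)
Conditions: hν (365 nm LEDs), AcOH (0.1 M), degassed EtOAc (0.01 M), 10 °C
Reagents that add atoms: none
Why: Acid-catalysed photochemical deconjugation of a 3-alkylcyclohex-2-enone (protonation of the twisted excited enone at C7, proton loss from the C17 methyl) gives the exocyclic β,γ-isomer, which accumulates because it does not absorb at 365 nm; the protected C12–O cannot add back to C8, and no stereocentre is touched.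

**Step 8**
Reactants: 13
Product: 14, haterumaimide G
Conditions: Yb(OTf)3 (30 mol%), MeOH, rt
Reagents that add atoms: none (methanol only removes the acyl group)
Why: Lanthanide-triflate-catalysed chemoselective methanolysis of the chelating methoxyacetate is essentially neutral, so the base-labile β,γ-enone, the imide, the C–Cl bond and all stereocentres are left intact.

---

**Compound list**
1 | (+)-sclareolide | C[C@@]12CC[C@H]3C(C)(C)CCC[C@]3(C)[C@H]1CC(=O)O2 | starting material
2 | N-tert-butyl-N-chloro-3,5-bis(trifluoromethyl)benzamide | CC(C)(C)N(Cl)C(=O)c1cc(cc(c1)C(F)(F)F)C(F)(F)F | starting material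
3 | 2α-chlorosclareolide | C[C@@]12CC[C@H]3C(C)(C)C[C@H](Cl)C[C@]3(C)[C@H]1CC(=O)O2 | intermediate
4 | methyl acetate | COC(C)=O | starting material
5 | (E)-exocyclic enol ether ester (lactone C=O → C=CH–CO2Me) | C[C@@]12CC[C@H]3C(C)(C)C[C@H](Cl)C[C@]3(C)[C@H]1C/C(=C\C(=O)OC)O2 | intermediate
6 | 2-bromoacetamide | NC(=O)CBr | starting material
7 | (12S,13R)-tetrahydrofuranyl ester–amide | C[C@@]12CC[C@H]3C(C)(C)C[C@H](Cl)C[C@]3(C)[C@H]1C[C@@H]([C@@H](CC(N)=O)C(=O)OC)O2 | intermediate
8 | (12S,13R)-tetrahydrofuranyl succinimide | C[C@@]12CC[C@H]3C(C)(C)C[C@H](Cl)C[C@]3(C)[C@H]1C[C@@H]([C@H]4CC(=O)NC4=O)O2 | intermediate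
9 | methoxyacetic anhydride | COCC(=O)OC(=O)COC | starting material
10 | Δ7-olefin, C12 methoxyacetate | CC1=CC[C@H]2C(C)(C)C[C@H](Cl)C[C@]2(C)[C@H]1C[C@H](OC(=O)COC)[C@H]1CC(=O)NC1=O | intermediate
11 | tert-butyl hydroperoxide | CC(C)(C)OO | starting material
12 | 7-en-6-one, C12 methoxyacetate | CC1=CC(=O)[C@H]2C(C)(C)C[C@H](Cl)C[C@]2(C)[C@H]1C[C@H](OC(=O)COC)[C@H]1CC(=O)NC1=O | intermediate
13 | 8(17)-en-6-one, C12 methoxyacetate | C=C1CC(=O)[C@H]2C(C)(C)C[C@H](Cl)C[C@]2(C)[C@H]1C[C@H](OC(=O)COC)[C@H]1CC(=O)NC1=O | intermediate
14 | haterumaimide G | C=C1CC(=O)[C@H]2C(C)(C)C[C@H](Cl)C[C@]2(C)[C@H]1C[C@H](O)[C@H]1CC(=O)NC1=O | target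

**Totals**
Total steps: 8. Longest linear sequence: 8 (from sclareolide).

**Three steps most likely to fail**
1. Step 3 (proposed new step). Risks: slow addition to the deactivated enol ether, premature reduction of the radical, and only modest face selectivity at C13. Fallback (known chemistry): an ionic sequence on 5 — α-face hydrogenation of the alkylidene tetrahydrofuran (H2, Pd/C) to set C12, C13 alkylation of the ester enolate with tert-butyl bromoacetate, chelation-controlled enolate re-protonation (Fráter–Seebach-type) to secure the syn isomer, then amide formation and imide closure.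
2. Step 5. Risks: the C8 cation may give Δ8(17)/Δ8(9) olefins or Wagner–Meerwein products. Fallback: open the ether under kinetic, base-buffered conditions (silyl triflate/2,6-lutidine) to the exocyclic olefin silyl ether, then move the double bond to Δ7 in a separate cobalt-hydride (HAT) olefin isomerisation before the C6 oxidation.
3. Step 7. Risks: poor twisting of the enone in the trans-decalin, competing Δ8(9) isomer or [2+2] dimerisation. Fallback: ionic deconjugation on a base-stable C12 silyl ether — form the linear dienolate (KHMDS, −78 °C) and protonate kinetically at C7 with AcOH; if C9 deprotonation competes, go through the C17 γ-bromide and a Zn/AcOH reductive transposition, which fixes the olefin at C8=C17.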